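The dihydrofuran ring (O1, C2, C3, C3a, C7a) is cut at O1–C7a and C3–C3a. Because C7a carries the ring oxygen next to the C7 methoxy carbon, the benzene ring can be drawn as a quinone monoketal (C7 ketal, C4 carbonyl) whose enone C3a=C7a accepts oxygen at C7a and carbon at C3a. A palladium-catalysed (3+2) cycloaddition of the alkoxide/π-allyl dipole from an enantioenriched 1-aryl-2-(benzoyloxy)but-3-en-1-ol onto this dienone forms both bonds in one operation, with C2 directing C3. Reduction and loss of water and methanol then aromatise the ring. The C3 vinyl group becomes CH2OH and the C5 acetal becomes the propenal.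

Key step: step 5

Remark: benzofuran numbering (O1, C2, C3, C3a, C4 to C7, C7a) is used for all bicyclic compounds; in step 3 the ligand antipode is written on the assumption that (R)-SEGPHOS delivers the 1S carbinol, and the other antipode would be taken if the sense is opposite.

Step 1
Reactants: 1 3,4-dihydroxy-5-methoxybenzaldehyde
Product: 2 3-methoxy-4,5-bis(methoxymethoxy)benzaldehyde
Conditions: MOMCl, i-Pr2NEt, CH2Cl2, 0 °C to rt
Reagents that add atoms: chloromethyl methyl ether, COCCl
Why: O-alkylation of both phenols (Williamson-type MOM protection) should give base-stable acetals that tolerate every step up to the acid unmasking in step 8.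

Step 2
Reactants: 3 acrolein; 4 benzoic anhydride
Product: 5 prop-2-ene-1,1-diyl dibenzoate
Conditions: H2SO4 (cat.), CH2Cl2, 0 °C to rt
Reagents that add atoms: none
Why: Acid-catalysed acylal formation (addition of the anhydride across the aldehyde C=O) should give the geminal dibenzoate that serves as allyl donor in step 3.

Step 3
Reactants: 2 3-methoxy-4,5-bis(methoxymethoxy)benzaldehyde; 5 prop-2-ene-1,1-diyl dibenzoate
Product: 6 (1S,2R)-1-hydroxy-1-[3-methoxy-4,5-bis(methoxymethoxy)phenyl]but-3-en-2-yl benzoate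
Conditions: [Ir(cod)Cl]2, (R)-SEGPHOS, 4-cyano-3-nitrobenzoic acid, Cs2CO3 (cat.), i-PrOH, THF, 90 °C
Reagents that add atoms: none
Why: Iridium-catalysed transfer-hydrogenative carbonyl (α-acyloxy)allylation: ionisation of 5 gives a (benzoyloxy)allyliridium species that adds to the aldehyde through a closed chair transition state, so the anti adduct should form with the carbinol configuration (the later C2) fixed by the chiral ligand.

Step 4
Reactants: 7 2-hydroxy-5-methoxybenzaldehyde
Product: 9 2-(dimethoxymethyl)-4,4-dimethoxycyclohexa-2,5-dien-1-one, via phenol dimethyl acetal 8 (not isolated)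
Conditions: HC(OMe)3, TsOH·H2O (cat.), MeOH, rt; then PhI(OAc)2, 0 °C
Reagents that add atoms: trimethyl orthoformate, COC(OC)OC; methanol, CO
Why: Acetalisation masks the aldehyde, and oxidative dearomatisation of the para-methoxyphenol by PhI(OAc)2 in methanol should then give the quinone monoketal, the masked form of the C4–C7 benzene ring.

Step 5
Reactants: 6 (1S,2R)-1-hydroxy-1-[3-methoxy-4,5-bis(methoxymethoxy)phenyl]but-3-en-2-yl benzoate; 9 2-(dimethoxymethyl)-4,4-dimethoxycyclohexa-2,5-dien-1-one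
Product: 10 (2R,3R,3aR,7aS)-5-(dimethoxymethyl)-3-ethenyl-7,7-dimethoxy-2-[3-methoxy-4,5-bis(methoxymethoxy)phenyl]-3,3a,7,7a-tetrahydro-1-benzofuran-4(2H)-one
Conditions: Pd2(dba)3·CHCl3, dppf, Cs2CO3, THF, 25 °C
Reagents that add atoms: none
Why: Proposed new method: zerovalent palladium ionises the allylic benzoate of 6 and Cs2CO3 frees the neighbouring hydroxyl, giving the alkoxide/π-allylpalladium dipole; its oxygen adds reversibly (oxa-Michael) to the β-carbon of the unsubstituted enone of 9 (the later C7a) and the enolate carbon (the later C3a) then attacks the proximal allyl terminus (C3) on the face opposite to palladium. The closest known reaction type is the palladium-catalysed formal (3+2) cycloaddition of vinyl epoxides or vinylethylene carbonates with electron-poor alkenes to give 3-vinyltetrahydrofurans; untested are the cross-conjugated dienone (quinone monoketal) acceptor and the hydroxy allylic benzoate as dipole source. The tetrahydrofuran ring closes in the C–C bond-forming event as a 5-exo allylic alkylation (attack at the distal CH2 would need a seven-membered ring), which makes the ring fusion cis. C2 is carried over from 6; C3 should be set trans to the C2 aryl group because the syn-allyl complex reacts through the conformer that keeps the small C2–H, not the aryl group, in the allyl plane (allylic 1,3-strain); C3a and C7a follow from the cis fusion and are erased in step 6. The step needs regioselectivity between the two enone units of 9 and C- over O-bonding: C–C bond formation at the acetal-bearing α-carbon would create a quaternary centre, and O-bonded adducts (carbonyl cycloadducts, vinyl epoxide) are re-ionised by zerovalent palladium whereas the C–C bond is not.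

Step 6
Reactants: 10 (2R,3R,3aR,7aS)-5-(dimethoxymethyl)-3-ethenyl-7,7-dimethoxy-2-[3-methoxy-4,5-bis(methoxymethoxy)phenyl]-3,3a,7,7a-tetrahydro-1-benzofuran-4(2H)-one
Product: 12 (2R,3R)-5-(dimethoxymethyl)-3-ethenyl-7-methoxy-2-[3-methoxy-4,5-bis(methoxymethoxy)phenyl]-2,3-dihydro-1-benzofuran, via allylic alcohol 11 (not isolated)
Conditions: NaBH4, CeCl3·7H2O, MeOH, −40 °C; aqueous work-up; then CSA (cat.), 4 Å MS, CH2Cl2, 0 °C to rt
Reagents that add atoms: none
Why: Luche 1,2-reduction followed by acid-promoted loss of methanol (through the C7 oxocarbenium ion) and of water (through an arenium ion) should aromatise the ring to the C7 anisole, erasing C3a and C7a while C2 and C3 are untouched.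

Step 7
Reactants: 12 (2R,3R)-5-(dimethoxymethyl)-3-ethenyl-7-methoxy-2-[3-methoxy-4,5-bis(methoxymethoxy)phenyl]-2,3-dihydro-1-benzofuran
Product: 14 [(2R,3S)-5-(dimethoxymethyl)-7-methoxy-2-[3-methoxy-4,5-bis(methoxymethoxy)phenyl]-2,3-dihydro-1-benzofuran-3-yl]methanol, via aldehyde 13 (not isolated)
Conditions: OsO4 (cat.), NaIO4, 2,6-lutidine, dioxane/H2O, rt; extractive work-up; then NaBH4, MeOH, 0 °C
Reagents that add atoms: osmium tetroxide (delivers the oxygen atom, regenerated by periodate), O=[Os](=O)(=O)=O; sodium periodate, [Na+].[O-]I(=O)(=O)=O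
Why: Lemieux–Johnson cleavage of the only alkene and immediate borohydride reduction of the epimerisable aldehyde should turn the vinyl group into CH2OH with the C3 geometry retained (the descriptor changes from 3R to 3S by priority only).

Step 8
Reactants: 14 [(2R,3S)-5-(dimethoxymethyl)-7-methoxy-2-[3-methoxy-4,5-bis(methoxymethoxy)phenyl]-2,3-dihydro-1-benzofuran-3-yl]methanol
Product: 15 (2R,3S)-2-(3,4-dihydroxy-5-methoxyphenyl)-3-(hydroxymethyl)-7-methoxy-2,3-dihydro-1-benzofuran-5-carbaldehyde
Conditions: 2 M HCl, THF, 40 °C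
Reagents that add atoms: water, O
Why: Acid hydrolysis should cleave the dimethyl acetal and both MOM ethers in one operation, and any reversible opening at the benzylic C2–O1 bond recloses to the trans ring anchored by C3.

Step 9
Reactants: 15 (2R,3S)-2-(3,4-dihydroxy-5-methoxyphenyl)-3-(hydroxymethyl)-7-methoxy-2,3-dihydro-1-benzofuran-5-carbaldehyde
Product: 16 cassyformin, (E)-3-[(2R,3S)-2-(3,4-dihydroxy-5-methoxyphenyl)-3-(hydroxymethyl)-7-methoxy-2,3-dihydro-1-benzofuran-5-yl]prop-2-enal
Conditions: Ph3P=CHCHO, toluene/THF, 80 °C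
Reagents that add atoms: (triphenylphosphoranylidene)acetaldehyde, O=CC=P(c1ccccc1)(c1ccccc1)c1ccccc1
Why: Wittig reaction of the stabilised formyl ylide with the aryl aldehyde should give the (E)-enal under neutral conditions that tolerate the free catechol and the primary alcohol.

Compound list
1 | 3,4-dihydroxy-5-methoxybenzaldehyde | COc1cc(C=O)cc(O)c1O | starting material
2 | 3-methoxy-4,5-bis(methoxymethoxy)benzaldehyde | COc1cc(C=O)cc(OCOC)c1OCOC | intermediate
3 | acrolein (prop-2-enal) | C=CC=O | starting material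
4 | benzoic anhydride | O=C(OC(=O)c1ccccc1)c1ccccc1 | starting material
5 | prop-2-ene-1,1-diyl dibenzoate | C=CC(OC(=O)c1ccccc1)OC(=O)c1ccccc1 | intermediate
6 | (1S,2R)-1-hydroxy-1-[3-methoxy-4,5-bis(methoxymethoxy)phenyl]but-3-en-2-yl benzoate (anti) | COc1cc([C@H](O)[C@H](OC(=O)c2ccccc2)C=C)cc(OCOC)c1OCOC | intermediate
7 | 2-hydroxy-5-methoxybenzaldehyde | COc1ccc(O)c(C=O)c1 | starting material
8 | 2-(dimethoxymethyl)-4-methoxyphenol | COc1ccc(O)c(C(OC)OC)c1 | intermediate
9 | 2-(dimethoxymethyl)-4,4-dimethoxycyclohexa-2,5-dien-1-one | COC(OC)C1=CC(OC)(OC)C=CC1=O | intermediate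
10 | (2R,3R,3aR,7aS)-5-(dimethoxymethyl)-3-ethenyl-7,7-dimethoxy-2-[3-methoxy-4,5-bis(methoxymethoxy)phenyl]-3,3a,7,7a-tetrahydro-1-benzofuran-4(2H)-one (cis-fused; aryl trans to vinyl; expected major isomer) | COc1cc([C@@H]2O[C@@H]3C(OC)(OC)C=C(C(OC)OC)C(=O)[C@@H]3[C@H]2C=C)cc(OCOC)c1OCOC | intermediate
11 | 4-hydroxy compound from 1,2-reduction of the ketone of 10 (configuration of 10 kept at C2, C3, C3a, C7a; both C4 epimers) | COc1cc([C@@H]2O[C@@H]3C(OC)(OC)C=C(C(OC)OC)C(O)[C@@H]3[C@H]2C=C)cc(OCOC)c1OCOC | intermediate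
12 | (2R,3R)-5-(dimethoxymethyl)-3-ethenyl-7-methoxy-2-[3-methoxy-4,5-bis(methoxymethoxy)phenyl]-2,3-dihydro-1-benzofuran | COc1cc([C@@H]2Oc3c(OC)cc(C(OC)OC)cc3[C@H]2C=C)cc(OCOC)c1OCOC | intermediate
13 | (2R,3R)-5-(dimethoxymethyl)-7-methoxy-2-[3-methoxy-4,5-bis(methoxymethoxy)phenyl]-2,3-dihydro-1-benzofuran-3-carbaldehyde | COc1cc([C@@H]2Oc3c(OC)cc(C(OC)OC)cc3[C@H]2C=O)cc(OCOC)c1OCOC | intermediate
14 | [(2R,3S)-5-(dimethoxymethyl)-7-methoxy-2-[3-methoxy-4,5-bis(methoxymethoxy)phenyl]-2,3-dihydro-1-benzofuran-3-yl]methanol | COc1cc([C@@H]2Oc3c(OC)cc(C(OC)OC)cc3[C@H]2CO)cc(OCOC)c1OCOC | intermediate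
15 | (2R,3S)-2-(3,4-dihydroxy-5-methoxyphenyl)-3-(hydroxymethyl)-7-methoxy-2,3-dihydro-1-benzofuran-5-carbaldehyde | COc1cc([C@@H]2Oc3c(OC)cc(C=O)cc3[C@H]2CO)cc(O)c1O | intermediate
16 | cassyformin, (E)-3-[(2R,3S)-2-(3,4-dihydroxy-5-methoxyphenyl)-3-(hydroxymethyl)-7-methoxy-2,3-dihydro-1-benzofuran-5-yl]prop-2-enal | COc1cc([C@@H]2Oc3c(OC)cc(/C=C/C=O)cc3[C@H]2CO)cc(O)c1O | target

Total step count: 9. Longest linear sequence: 7 steps (1, 3, 5, 6, 7, 8, 9, from 3,4-dihydroxy-5-methoxybenzaldehyde).

Steps most likely to fail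

1. Step 5 (Proposed new method). The alkoxide/π-allylpalladium dipole may be lost by β-hydride elimination or by closure to a 2,5-dihydrofuran before the weakly activated dienone intercepts it, and the ring-closing allylation may show poor facial selectivity at C3. The fallback uses known chemistry, sets out from 2 and comes back at 15; in it the ring oxygen is supplied by a phenol. Horner–Wadsworth–Emmons olefination of 2 (triethyl phosphonoacetate, NaH, THF) should give ethyl (E)-3-[3-methoxy-4,5-bis(methoxymethoxy)phenyl]prop-2-enoate F1. DIBAL-H reduction should give (E)-3-[3-methoxy-4,5-bis(methoxymethoxy)phenyl]prop-2-en-1-ol F2, and methyl chloroformate with pyridine its carbonate, methyl (E)-3-[3-methoxy-4,5-bis(methoxymethoxy)phenyl]prop-2-en-1-yl carbonate F3. Iridium-catalysed branched-selective asymmetric allylic etherification ([Ir(cod)Cl]2, a BINOL-derived N,N-bis(1-phenylethyl)phosphoramidite, THF) with the sodium phenoxide of commercial 4-hydroxy-3-iodo-5-methoxybenzaldehyde should give 3-iodo-5-methoxy-4-{[(1R)-1-[3-methoxy-4,5-bis(methoxymethoxy)phenyl]prop-2-en-1-yl]oxy}benzaldehyde F4. A 5-exo aryl radical cyclisation with trapping of the primary radical (Bu3SnH, TEMPO, benzene, 70 °C) should give the trans alkoxyamine (2R,3S)-7-methoxy-2-[3-methoxy-4,5-bis(methoxymethoxy)phenyl]-3-{[(2,2,6,6-tetramethylpiperidin-1-yl)oxy]methyl}-2,3-dihydro-1-benzofuran-5-carbaldehyde F5. Zn in AcOH should cleave the N–O bond to (2R,3S)-3-(hydroxymethyl)-7-methoxy-2-[3-methoxy-4,5-bis(methoxymethoxy)phenyl]-2,3-dihydro-1-benzofuran-5-carbaldehyde F6. 2 M HCl in THF then removes the MOM groups to give 15, which rejoins the route at step 9.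

2. Step 6. Hydrolysis of the C7 dimethyl ketal may compete with elimination of methanol during the acid-promoted aromatisation, which would cost the C7 methyl ether. The fallback sets out from 10 and comes back at 12 by accepting the hydrolytic pathway. After the same Luche reduction, oxalic acid in wet THF should convert crude 11 by ketal hydrolysis and dehydration (the aldehyde acetal is lost as well) into (2R,3R)-3-ethenyl-7-hydroxy-2-[3-methoxy-4,5-bis(methoxymethoxy)phenyl]-2,3-dihydro-1-benzofuran-5-carbaldehyde F7. MeI and K2CO3 in acetone should methylate the phenol to (2R,3R)-3-ethenyl-7-methoxy-2-[3-methoxy-4,5-bis(methoxymethoxy)phenyl]-2,3-dihydro-1-benzofuran-5-carbaldehyde F8. HC(OMe)3 with PPTS in MeOH re-forms the dimethyl acetal 12.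

3. Step 7. The β-aryloxy aldehyde 13 may enolise and expel the phenoxide (ring opening and reclosure), which would scramble C2 and C3. The fallback sets out from 10 and comes back at 14 by cleaving the vinyl group before aromatisation, while the β-oxygen is still an alkyl ether and a poor leaving group. OsO4 (cat.), NaIO4 and 2,6-lutidine on 10 should give (2R,3R,3aR,7aS)-5-(dimethoxymethyl)-7,7-dimethoxy-2-[3-methoxy-4,5-bis(methoxymethoxy)phenyl]-4-oxo-2,3,3a,4,7,7a-hexahydro-1-benzofuran-3-carbaldehyde F9. NaBH4 with CeCl3·7H2O should reduce both carbonyl groups to the diol, 5-(dimethoxymethyl)-3-(hydroxymethyl)-7,7-dimethoxy-2-[3-methoxy-4,5-bis(methoxymethoxy)phenyl]-2,3,3a,4,7,7a-hexahydro-1-benzofuran-4-ol F10 (both C4 epimers). CSA with 4 Å MS in CH2Cl2 then eliminates water and methanol to give 14, which rejoins the route at step 8.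

Further compounds
F1 | step 5 | ethyl (E)-3-[3-methoxy-4,5-bis(methoxymethoxy)phenyl]prop-2-enoate | CCOC(=O)/C=C/c1cc(OC)c(OCOC)c(OCOC)c1
F2 | step 5 | (E)-3-[3-methoxy-4,5-bis(methoxymethoxy)phenyl]prop-2-en-1-ol | OC/C=C/c1cc(OC)c(OCOC)c(OCOC)c1
F3 | step 5 | methyl (E)-3-[3-methoxy-4,5-bis(methoxymethoxy)phenyl]prop-2-en-1-yl carbonate | COC(=O)OC/C=C/c1cc(OC)c(OCOC)c(OCOC)c1
F4 | step 5 | 3-iodo-5-methoxy-4-{[(1R)-1-[3-methoxy-4,5-bis(methoxymethoxy)phenyl]prop-2-en-1-yl]oxy}benzaldehyde | COc1cc([C@@H](C=C)Oc2c(I)cc(C=O)cc2OC)cc(OCOC)c1OCOC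
F5 | step 5 | (2R,3S)-7-methoxy-2-[3-methoxy-4,5-bis(methoxymethoxy)phenyl]-3-{[(2,2,6,6-tetramethylpiperidin-1-yl)oxy]methyl}-2,3-dihydro-1-benzofuran-5-carbaldehyde | COc1cc([C@@H]2Oc3c(OC)cc(C=O)cc3[C@H]2CON4C(C)(C)CCCC4(C)C)cc(OCOC)c1OCOC
F6 | step 5 | (2R,3S)-3-(hydroxymethyl)-7-methoxy-2-[3-methoxy-4,5-bis(methoxymethoxy)phenyl]-2,3-dihydro-1-benzofuran-5-carbaldehyde | COc1cc([C@@H]2Oc3c(OC)cc(C=O)cc3[C@H]2CO)cc(OCOC)c1OCOC
F7 | step 6 | (2R,3R)-3-ethenyl-7-hydroxy-2-[3-methoxy-4,5-bis(methoxymethoxy)phenyl]-2,3-dihydro-1-benzofuran-5-carbaldehyde | COc1cc([C@@H]2Oc3c(O)cc(C=O)cc3[C@H]2C=C)cc(OCOC)c1OCOC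
F8 | step 6 | (2R,3R)-3-ethenyl-7-methoxy-2-[3-methoxy-4,5-bis(methoxymethoxy)phenyl]-2,3-dihydro-1-benzofuran-5-carbaldehyde | COc1cc([C@@H]2Oc3c(OC)cc(C=O)cc3[C@H]2C=C)cc(OCOC)c1OCOC
F9 | step 7 | (2R,3R,3aR,7aS)-5-(dimethoxymethyl)-7,7-dimethoxy-2-[3-methoxy-4,5-bis(methoxymethoxy)phenyl]-4-oxo-2,3,3a,4,7,7a-hexahydro-1-benzofuran-3-carbaldehyde | COc1cc([C@@H]2O[C@@H]3C(OC)(OC)C=C(C(OC)OC)C(=O)[C@@H]3[C@H]2C=O)cc(OCOC)c1OCOC
F10 | step 7 | 5-(dimethoxymethyl)-3-(hydroxymethyl)-7,7-dimethoxy-2-[3-methoxy-4,5-bis(methoxymethoxy)phenyl]-2,3,3a,4,7,7a-hexahydro-1-benzofuran-4-ol (configuration of F9 kept; both C4 epimers) | COc1cc([C@@H]2O[C@@H]3C(OC)(OC)C=C(C(OC)OC)C(O)[C@@H]3[C@H]2CO)cc(OCOC)c1OCOC
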